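**Plan**

1. Numbering: the core is numbered as a naphthalen-2(1H)-one. Ring B = C-1 (CHMe), C-2 (C=O), C-3 (CHMe), C-4 (CH2), C-4a, C-8a; ring A = C-4a, C-5 (=CH), C-6 (CMe), C-7 (acetonyl), C-8 (side chain), C-8a.
2. Retrosynthetic cuts, in order: the acetonyl C=O (from a C-7 propargyl group); the ring B bonds C-4–C-4a and C-2–C-3 (Michael–Dieckmann annulation with allyl acrylate); the C-7 substituent (propargyl addition, then oxidative 1,3-carbonyl transposition); the C-8–side-chain bond (enolate alkenylation with a vinyl iodide).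
3. Enabling feature: C-5, the vinylic CH of the ring A diene, stands 1,5 to the ring B carbonyl C-2 (C-5, C-4a, C-4, C-3, C-2). Carried as a ketone, C-5 makes C-4a an enolate carbon, so C-4/C-3 can come from an acrylate and C-2 from the ester on the C-8a side arm; the same ketone later leaves as an enol triflate to give C-4a=C-5.
4. Forward: ring A is (R)-carvone (isopropenyl becomes C-1/C-2, carbonyl carbon becomes C-7); the side chain is joined at C-8; the carbonyl is moved to C-5; ring B is closed; the diene and the acetonyl ketone are set free last.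
5. Stereochemistry: C-8a is bought with (R)-carvone; C-8 follows by trans equilibration next to the ketone; C-1 and C-3 are equilibrated to the all-equatorial ketone; the side-chain quaternary centre comes from a Sharpless epoxidation and a stereospecific 1,2-alkenyl shift.

Key step: step 15

Remark: the side-arm CH(Me) centre (future C-1) forms unselectively in step 9 and is carried as both epimers until step 18; such centres are left unassigned in the SMILES. "SC" below is the (1E,3S,4E)-3-(tert-butyldimethylsilyloxymethyl)-6-methoxy-2,3-dimethyl-6-oxohexa-1,4-dien-1-yl group delivered by 12.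

**Route**

Step 1
Reactants: 1 prop-2-yn-1-ol
Product: 3 (E)-3-iodo-2-methylprop-2-en-1-ol, via alkenylalane 2 (not isolated)
Conditions: Me3Al (3 equiv), Cp2ZrCl2 (25 mol %), CH2Cl2, 0 to 23 °C; then I2, THF, −30 to 0 °C
Reagents that add atoms: trimethylaluminium C[Al](C)C; iodine [I][I]
Why: Negishi zirconium-catalysed carboalumination adds methyl and aluminium syn across the alkyne with aluminium at the terminus, and iodinolysis of the C–Al bond with retention should give the E iodoalkene.

Step 2
Reactants: 3 (E)-3-iodo-2-methylprop-2-en-1-ol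
Product: 4 (E)-3-iodo-2-methylprop-2-enal
Conditions: MnO2, CH2Cl2, 23 °C
Reagents that add atoms: none
Why: MnO2 oxidation of an allylic alcohol should stop at the enal and leave the vinyl iodide and the alkene geometry untouched.

Step 3
Reactants: 4 (E)-3-iodo-2-methylprop-2-enal; 5 ethyl 2-(triphenylphosphoranylidene)propanoate
Product: 6 ethyl (2E,4E)-5-iodo-2,4-dimethylpenta-2,4-dienoate
Conditions: CH2Cl2, 23 to 40 °C
Reagents that add atoms: none
Why: Wittig olefination with a stabilised α-methyl ylide should give the E trisubstituted enoate.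

Step 4
Reactants: 6 ethyl (2E,4E)-5-iodo-2,4-dimethylpenta-2,4-dienoate
Product: 7 (2E,4E)-5-iodo-2,4-dimethylpenta-2,4-dien-1-ol
Conditions: iBu2AlH (2.2 equiv), CH2Cl2, −78 °C; aq. potassium sodium tartrate
Reagents that add atoms: none
Why: iBu2AlH reduces the conjugated ester 1,2 to the allylic alcohol without touching the vinyl iodide.

Step 5
Reactants: 7 (2E,4E)-5-iodo-2,4-dimethylpenta-2,4-dien-1-ol
Product: 8 [(2R,3R)-3-[(E)-1-iodoprop-1-en-2-yl]-2-methyloxiran-2-yl]methanol
Conditions: Ti(OiPr)4 (10 mol %), D-(−)-diethyl tartrate (12 mol %), tBuOOH, 4 Å molecular sieves, CH2Cl2, −20 °C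
Reagents that add atoms: tert-butyl hydroperoxide CC(C)(C)OO
Why: Sharpless asymmetric epoxidation is directed by the hydroxyl group to the allylic alkene only, and the D-(−)-tartrate catalyst should deliver oxygen to the face that gives the (2R,3R)-epoxide.

Step 6
Reactants: 8 [(2R,3R)-3-[(E)-1-iodoprop-1-en-2-yl]-2-methyloxiran-2-yl]methanol
Product: 9 tert-butyl{[(2R,3R)-3-[(E)-1-iodoprop-1-en-2-yl]-2-methyloxiran-2-yl]methoxy}dimethylsilane
Conditions: tBuMe2SiCl, imidazole, DMF, 23 °C
Reagents that add atoms: tert-butyldimethylsilyl chloride CC(C)(C)[Si](C)(C)Cl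
Why: Standard silylation of the primary alcohol gives the epoxy silyl ether needed for the rearrangement.

Step 7
Reactants: 9 tert-butyl{[(2R,3R)-3-[(E)-1-iodoprop-1-en-2-yl]-2-methyloxiran-2-yl]methoxy}dimethylsilane
Product: 10 (2S,3E)-2-(tert-butyldimethylsilyloxymethyl)-4-iodo-2,3-dimethylbut-3-enal
Conditions: MeAl(OC6H2-4-Br-2,6-tBu2)2 (2 equiv), CH2Cl2, −78 °C
Reagents that add atoms: none
Why: Lewis-acid epoxy silyl ether rearrangement (semipinacol-type) opens the tertiary C–O bond while the alkenyl group shifts from C-3 to C-2 anti to the leaving oxygen, so the quaternary centre should form with inversion as the S aldehyde and the alkene geometry is kept.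

Step 8
Reactants: 10 (2S,3E)-2-(tert-butyldimethylsilyloxymethyl)-4-iodo-2,3-dimethylbut-3-enal; 11 methyl 2-(dimethoxyphosphoryl)acetate
Product: 12 methyl (2E,4S,5E)-4-(tert-butyldimethylsilyloxymethyl)-6-iodo-4,5-dimethylhexa-2,5-dienoate
Conditions: NaH, THF, 0 to 23 °C
Reagents that add atoms: none
Why: Horner–Wadsworth–Emmons olefination of the non-enolisable aldehyde should give the E enoate without risk to the quaternary centre.

Step 9
Reactants: 13 (R)-(−)-carvone
Product: 15 (5R)-5-(1-hydroxypropan-2-yl)-2-methylcyclohex-2-en-1-ol, via borane adduct 14 (not isolated)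
Conditions: 9-borabicyclo[3.3.1]nonane (2.5 equiv), THF, 0 to 23 °C; then NaOH, H2O2, 0 °C
Reagents that add atoms: hydrogen peroxide OO
Why: The borane reduces the enone carbonyl 1,2 and hydroborates the 1,1-disubstituted alkene at its terminal carbon (hydroboration–oxidation); the carbinol centre is removed in step 10 and the new CH(Me) centre is not controlled here but settled in step 18.

Step 10
Reactants: 15 (5R)-5-(1-hydroxypropan-2-yl)-2-methylcyclohex-2-en-1-ol
Product: 16 2-[(1R)-4-methyl-5-oxocyclohex-3-en-1-yl]propanoic acid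
Conditions: CrO3, H2SO4, acetone/H2O, 0 °C
Reagents that add atoms: water O
Why: Jones oxidation returns the allylic alcohol to the enone and takes the primary alcohol through the aldehyde hydrate to the acid in one operation.

Step 11
Reactants: 16 2-[(1R)-4-methyl-5-oxocyclohex-3-en-1-yl]propanoic acid
Product: 17 methyl 2-[(1R)-4-methyl-5-oxocyclohex-3-en-1-yl]propanoate
Conditions: MeI, K2CO3, DMF, 23 °C
Reagents that add atoms: iodomethane C[I]
Why: O-alkylation of the carboxylate gives the methyl ester that later serves as the acyl acceptor for ring B.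

Step 12
Reactants: 17 methyl 2-[(1R)-4-methyl-5-oxocyclohex-3-en-1-yl]propanoate; 12 methyl (2E,4S,5E)-4-(tert-butyldimethylsilyloxymethyl)-6-iodo-4,5-dimethylhexa-2,5-dienoate
Product: 18 α′-alkenylated enone (17 with SC on the ring CH2 next to the ketone and trans to the propanoate arm)
Conditions: LiN(SiMe3)2 (1.1 equiv), THF, −78 °C; then 12, Pd2(dba)3 (2.5 mol %), P(tBu)3 (10 mol %), 23 to 40 °C
Reagents that add atoms: none
Why: Palladium-catalysed alkenylation of the kinetic α′ ketone enolate joins the fragments with retention of the E alkene, and the new C-8 centre, still enolisable, should settle trans to the neighbouring arm under the basic conditions.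

Step 13
Reactants: 18 α′-alkenylated enone; 19 3-bromo-1-(trimethylsilyl)prop-1-yne
Product: 20 tertiary allylic alcohol (18 with C=O converted into C(OH)CH2C≡CSiMe3)
Conditions: Zn dust, THF, 0 to 23 °C; aq. NH4Cl
Reagents that add atoms: none
Why: Barbier propargylation through the non-basic allenylzinc reagent adds 1,2 to the hindered enone through its unsubstituted terminus, leaving esters and the acidic C-8 hydrogen alone; the carbinol configuration is immaterial.

Step 14
Reactants: 20 tertiary allylic alcohol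
Product: 21 transposed enone (2-methylcyclohex-2-en-1-one with 3-[3-(trimethylsilyl)prop-2-yn-1-yl], 4-SC and 5-(1-methoxy-1-oxopropan-2-yl), 4,5-trans)
Conditions: [C5H5NH][CrO3Cl], 4 Å molecular sieves, CH2Cl2, 23 °C
Reagents that add atoms: pyridinium chlorochromate c1cc[nH+]cc1.[O-][Cr](=O)(=O)Cl
Why: Babler–Dauben oxidative transposition (1,3-shift of the chromate ester, then oxidation) moves the oxygen to the future C-5 and leaves the propargyl group on the future C-7.

Step 15
Reactants: 21 transposed enone; 22 prop-2-en-1-yl prop-2-enoate (allyl acrylate)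
Product: 24 allyl 1,6-dimethyl-2,5-dioxo-8-SC-7-[3-(trimethylsilyl)prop-2-yn-1-yl]-1,2,3,4,4a,5,8,8a-octahydronaphthalene-3-carboxylate, via lithium enolate 23 (not isolated)
Conditions: LiN(iPr)2 (1.05 equiv), THF, −78 °C; 22 (1.05 equiv), −78 to 0 °C; AcOH
Reagents that add atoms: none
Why: LiN(iPr)2 removes an α′ proton of enone 21 at C-4a under kinetic control, the lithium dienolate adds 1,4 to allyl acrylate (bond C-4a–C-4), and the ester enolate 23 attacks the methyl ester of the C-8a arm (bond C-3–C-2) with loss of methoxide, which then deprotonates the β-keto ester and makes the closure irreversible. The closest known reaction type is the Michael–Dieckmann annulation of a ketone enolate with an acrylate. Ring B closes by 6-exo-trig attack of the enolate carbon on the ester carbonyl. C-4a should be set trans to the C-8a arm by attack anti to the neighbouring substituent and is erased in step 16; C-3 is an enolised β-keto ester carbon and C-1 stays an epimer mixture, both settled in step 18. The step needs α′ and not γ deprotonation, which kinetic base at −78 °C secures, and Dieckmann closure instead of a second Michael addition to C-7, which is disfavoured because C-7 is fully substituted and that closure would force the C-4a, C-8a and C-8 substituents all axial.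

Step 16
Reactants: 24 bicyclic β-keto ester
Product: 26 allyl 1,3,6-trimethyl-2-oxo-5-(trifluoromethylsulfonyloxy)-8-SC-7-[3-(trimethylsilyl)prop-2-yn-1-yl]-1,2,3,4,8,8a-hexahydronaphthalene-3-carboxylate, via enolate triflate 25 (not isolated)
Conditions: KN(SiMe3)2 (2.2 equiv), THF, −78 °C; PhNTf2 (1.05 equiv); then MeI (3 equiv), −78 to 0 °C
Reagents that add atoms: N-phenylbis(trifluoromethanesulfonimide) O=S(=O)(N(c1ccccc1)S(=O)(=O)C(F)(F)F)C(F)(F)F; iodomethane C[I]
Why: With the C-2 ketone masked as its β-keto ester enolate, the second equivalent of base removes the α′ proton at C-4a, the more basic ketone dienolate is O-sulfonylated (enol triflate formation) and the stabilised enolate is then C-methylated, which fixes the diene position and erases the C-4a centre.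

Step 17
Reactants: 26 dienyl triflate
Product: 27 1,3,6-trimethyl-8-SC-7-[3-(trimethylsilyl)prop-2-yn-1-yl]-3,4,8,8a-tetrahydronaphthalen-2(1H)-one
Conditions: Pd(OAc)2 (10 mol %), PPh3 (20 mol %), HCO2H, Et3N, DMF, 50 °C
Reagents that add atoms: none
Why: Zerovalent palladium inserts into the enol triflate and ionises the allyl ester while formate supplies hydride to both (enol triflate hydrogenolysis and deallylative decarboxylation of a β-keto ester), which should give the ring A diene and the C-2 ketone, with C-3 formed unselectively by enol protonation.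

Step 18
Reactants: 27 silylated diene ketone
Product: 29 target analogue with prop-2-yn-1-yl at C-7 (free acid and alcohol), via desilylated methyl ester 28 (not isolated)
Conditions: Bu4NF, THF, 23 °C; then LiOH, MeOH/H2O, 40 °C; aq. HCl to pH 4
Reagents that add atoms: lithium hydroxide [Li+].[OH-]
Why: Fluoride cleaves the O–Si and C(sp)–Si bonds, and hydroxide saponifies the ester and equilibrates C-1 and C-3 through the C-2 enolate to the all-equatorial cis-1,3-dimethyl ketone, which is the target configuration.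

Step 19
Reactants: 29 alkyne acid
Product: 30 target CNP0260948.1
Conditions: Ph3PAuNTf2 (3 mol %), H2O, 1,4-dioxane, 40 °C
Reagents that add atoms: water O
Why: Gold-catalysed Markovnikov hydration of the terminal alkyne gives the methyl ketone under near-neutral conditions, so the β,γ-unsaturated acetonyl group should not move into conjugation.

**Compound list**

1 | prop-2-yn-1-ol | C#CCO | starting material
2 | dimethylaluminium (E)-3-(dimethylalumanyl)-2-methylprop-2-en-1-olate (not isolated) | C[Al](C)OC/C(C)=C/[Al](C)C | intermediate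
3 | (E)-3-iodo-2-methylprop-2-en-1-ol | OC/C(C)=C/I | intermediate
4 | (E)-3-iodo-2-methylprop-2-enal | O=C/C(C)=C/I | intermediate
5 | ethyl 2-(triphenylphosphoranylidene)propanoate | CCOC(=O)C(C)=P(c1ccccc1)(c1ccccc1)c1ccccc1 | starting material
6 | ethyl (2E,4E)-5-iodo-2,4-dimethylpenta-2,4-dienoate | CCOC(=O)/C(C)=C/C(C)=C/I | intermediate
7 | (2E,4E)-5-iodo-2,4-dimethylpenta-2,4-dien-1-ol | OC/C(C)=C/C(C)=C/I | intermediate
8 | [(2R,3R)-3-[(E)-1-iodoprop-1-en-2-yl]-2-methyloxiran-2-yl]methanol | OC[C@@]1(C)O[C@@H]1/C(C)=C/I | intermediate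
9 | tert-butyl{[(2R,3R)-3-[(E)-1-iodoprop-1-en-2-yl]-2-methyloxiran-2-yl]methoxy}dimethylsilane | CC(C)(C)[Si](C)(C)OC[C@@]1(C)O[C@@H]1/C(C)=C/I | intermediate
10 | (2S,3E)-2-(tert-butyldimethylsilyloxymethyl)-4-iodo-2,3-dimethylbut-3-enal | O=C[C@](C)(CO[Si](C)(C)C(C)(C)C)/C(C)=C/I | intermediate
11 | methyl 2-(dimethoxyphosphoryl)acetate | COC(=O)CP(=O)(OC)OC | starting material
12 | methyl (2E,4S,5E)-4-(tert-butyldimethylsilyloxymethyl)-6-iodo-4,5-dimethylhexa-2,5-dienoate | COC(=O)/C=C/[C@](C)(CO[Si](C)(C)C(C)(C)C)/C(C)=C/I | intermediate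
13 | (R)-(−)-carvone | O=C1C(C)=CC[C@@H](C(C)=C)C1 | starting material
14 | B-alkyl borane and O-borinate adduct of reduced carvone (not isolated) | CC1=CC[C@@H](C(C)CB2C3CCCC2CCC3)CC1OB2C3CCCC2CCC3 | intermediate
15 | (5R)-5-(1-hydroxypropan-2-yl)-2-methylcyclohex-2-en-1-ol (isomers at C-1 and at the side-chain CH) | CC1=CC[C@@H](C(C)CO)CC1O | intermediate
16 | 2-[(1R)-4-methyl-5-oxocyclohex-3-en-1-yl]propanoic acid (both epimers at propanoic C-2) | O=C1C(C)=CC[C@@H](C(C)C(=O)O)C1 | intermediate
17 | methyl 2-[(1R)-4-methyl-5-oxocyclohex-3-en-1-yl]propanoate (both epimers at propanoate C-2) | O=C1C(C)=CC[C@@H](C(C)C(=O)OC)C1 | intermediate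
18 | α′-alkenylated enone: 17 with SC on the ring carbon next to the ketone, trans to the propanoate arm | O=C1C(C)=CC[C@@H](C(C)C(=O)OC)[C@@H]1/C=C(\C)[C@](C)(/C=C/C(=O)OC)CO[Si](C)(C)C(C)(C)C | intermediate
19 | 3-bromo-1-(trimethylsilyl)prop-1-yne | C[Si](C)(C)C#CCBr | starting material
20 | tertiary allylic alcohol: 18 with C=O converted into C(OH)CH2C≡CSiMe3 (either carbinol epimer) | OC1(CC#C[Si](C)(C)C)C(C)=CC[C@@H](C(C)C(=O)OC)[C@@H]1/C=C(\C)[C@](C)(/C=C/C(=O)OC)CO[Si](C)(C)C(C)(C)C | intermediate
21 | transposed enone: 2-methylcyclohex-2-en-1-one with 3-[3-(trimethylsilyl)prop-2-yn-1-yl], 4-SC, 5-(1-methoxy-1-oxopropan-2-yl), 4,5-trans | C[Si](C)(C)C#CCC1=C(C)C(=O)C[C@@H](C(C)C(=O)OC)[C@@H]1/C=C(\C)[C@](C)(/C=C/C(=O)OC)CO[Si](C)(C)C(C)(C)C | intermediate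
22 | prop-2-en-1-yl prop-2-enoate (allyl acrylate) | C=CC(=O)OCC=C | starting material
23 | lithium ester enolate of the Michael adduct at C-4a (not isolated) | C[Si](C)(C)C#CCC1=C(C)C(=O)[C@H](CC=C([O-])OCC=C)[C@@H](C(C)C(=O)OC)[C@@H]1/C=C(\C)[C@](C)(/C=C/C(=O)OC)CO[Si](C)(C)C(C)(C)C.[Li+] | intermediate
24 | allyl 1,6-dimethyl-2,5-dioxo-8-SC-7-[3-(trimethylsilyl)prop-2-yn-1-yl]-1,2,3,4,4a,5,8,8a-octahydronaphthalene-3-carboxylate (trans-fused; C-1 and C-3 unassigned) | C[Si](C)(C)C#CCC1=C(C)C(=O)[C@@H]2CC(C(=O)OCC=C)C(=O)C(C)[C@H]2[C@@H]1/C=C(\C)[C@](C)(/C=C/C(=O)OC)CO[Si](C)(C)C(C)(C)C | intermediate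
25 | potassium β-keto ester enolate of the C-5 enol triflate (not isolated) | C[Si](C)(C)C#CCC1=C(C)C(OS(=O)(=O)C(F)(F)F)=C2CC(C(=O)OCC=C)=C([O-])C(C)[C@H]2[C@@H]1/C=C(\C)[C@](C)(/C=C/C(=O)OC)CO[Si](C)(C)C(C)(C)C.[K+] | intermediate
26 | allyl 1,3,6-trimethyl-2-oxo-5-(trifluoromethylsulfonyloxy)-8-SC-7-[3-(trimethylsilyl)prop-2-yn-1-yl]-1,2,3,4,8,8a-hexahydronaphthalene-3-carboxylate (C-1 and C-3 unassigned) | C[Si](C)(C)C#CCC1=C(C)C(OS(=O)(=O)C(F)(F)F)=C2CC(C)(C(=O)OCC=C)C(=O)C(C)[C@H]2[C@@H]1/C=C(\C)[C@](C)(/C=C/C(=O)OC)CO[Si](C)(C)C(C)(C)C | intermediate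
27 | 1,3,6-trimethyl-8-SC-7-[3-(trimethylsilyl)prop-2-yn-1-yl]-3,4,8,8a-tetrahydronaphthalen-2(1H)-one (C-1 and C-3 epimers) | C[Si](C)(C)C#CCC1=C(C)C=C2CC(C)C(=O)C(C)[C@H]2[C@@H]1/C=C(\C)[C@](C)(/C=C/C(=O)OC)CO[Si](C)(C)C(C)(C)C | intermediate
28 | desilylated methyl ester: 27 with free CH2OH and terminal alkyne (not isolated) | C#CCC1=C(C)C=C2CC(C)C(=O)C(C)[C@H]2[C@@H]1/C=C(\C)[C@](C)(/C=C/C(=O)OC)CO | intermediate
29 | alkyne acid: the target with prop-2-yn-1-yl at C-7 in place of 2-oxopropyl, (1R,3S,8S,8aR) core | C#CCC1=C(C)C=C2C[C@H](C)C(=O)[C@H](C)[C@H]2[C@@H]1/C=C(\C)[C@](C)(/C=C/C(=O)O)CO | intermediate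
30 | CNP0260948.1: (1R,3S,8S,8aR) core, (S) quaternary centre, E,E side chain | CC(=O)CC1=C(C)C=C2C[C@H](C)C(=O)[C@H](C)[C@H]2[C@@H]1/C=C(\C)[C@](C)(/C=C/C(=O)O)CO | target

**Count and risks**

Total: 19 steps. Longest linear sequence: 16 steps (steps 1 to 8, then 12 to 19).

Step 15. The ester enolate may add a second time, to C-7, and give a bicyclo[2.2.2]octanone; the acrylate may polymerise; or proton transfer may stop the sequence after the Michael addition. Fallback: the two bonds are made in separate operations, first under Lewis-acid and then under thermodynamic conditions. Setting out from 21, LiN(iPr)2 and Me3SiCl give the cross-conjugated silyl dienol ether F1. Mukaiyama–Michael addition of F1 to 22 with Me3SiNTf2 as catalyst gives, after aqueous work-up, the isolated keto diester F2. Dieckmann condensation of F2 with NaH in THF comes back to the route at 24.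

Step 12. Reductive elimination from the hindered palladium enolate may be slow, and the new alkene may move into conjugation with the ketone or lose its geometry under the basic conditions. Fallback with reversed polarity: setting out from 17, LiN(SiMe3)2 then N-bromosuccinimide give the α′-bromo ketone F3. Compound 12 is converted with bis(pinacolato)diboron, PdCl2(dppf) and KOPh into the alkenylboronic pinacol ester F4. Nickel-catalysed Suzuki–Miyaura coupling of the secondary bromide F3 with F4 (NiCl2·glyme, bathophenanthroline, KOtBu, sBuOH), followed by equilibration with Et3N, comes back to the route at 18.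

Step 16. Deprotonation at the γ-carbon C-8 would lead to the linear dienyl triflate and scramble C-8, and the β-keto ester enolate may be sulfonylated as well. Fallback without an enol triflate: setting out from 24, K2CO3 and MeI give the C-3 methylated diketo ester F5. p-Toluenesulfonyl hydrazide should condense with the less hindered enone carbonyl to give the tosylhydrazone F6. A Shapiro reaction (LiN(iPr)2, THF, −78 to 0 °C, then water) removes the α′ proton at C-4a and gives the diene F7. Deallylative decarboxylation of F7 under the conditions of step 17 comes back to the route at 27.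

**Further compounds**

F1 | step 15 | cross-conjugated trimethylsilyl dienol ether of 21 | C[Si](C)(C)C#CCC1=C(C)C(O[Si](C)(C)C)=C[C@@H](C(C)C(=O)OC)[C@@H]1/C=C(\C)[C@](C)(/C=C/C(=O)OC)CO[Si](C)(C)C(C)(C)C
F2 | step 15 | keto diester (21 with CH2CH2CO2allyl at C-4a, trans to the arm) | C[Si](C)(C)C#CCC1=C(C)C(=O)[C@H](CCC(=O)OCC=C)[C@@H](C(C)C(=O)OC)[C@@H]1/C=C(\C)[C@](C)(/C=C/C(=O)OC)CO[Si](C)(C)C(C)(C)C
F3 | step 12 | methyl 2-[(1S)-2-bromo-4-methyl-3-oxocyclohex-4-en-1-yl]propanoate (α′-bromo ketone of 17) | O=C1C(C)=CC[C@@H](C(C)C(=O)OC)C1Br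
F4 | step 12 | alkenylboronic pinacol ester of 12 (Bpin in place of iodine) | COC(=O)/C=C/[C@](C)(CO[Si](C)(C)C(C)(C)C)/C(C)=C/B1OC(C)(C)C(C)(C)O1
F5 | step 16 | 24 methylated at C-3 | C[Si](C)(C)C#CCC1=C(C)C(=O)[C@@H]2CC(C)(C(=O)OCC=C)C(=O)C(C)[C@H]2[C@@H]1/C=C(\C)[C@](C)(/C=C/C(=O)OC)CO[Si](C)(C)C(C)(C)C
F6 | step 16 | C-5 tosylhydrazone of F5 | C[Si](C)(C)C#CCC1=C(C)C(=NNS(=O)(=O)c3ccc(C)cc3)[C@@H]2CC(C)(C(=O)OCC=C)C(=O)C(C)[C@H]2[C@@H]1/C=C(\C)[C@](C)(/C=C/C(=O)OC)CO[Si](C)(C)C(C)(C)C
F7 | step 16 | diene β-keto allyl ester (26 with H in place of the triflate) | C[Si](C)(C)C#CCC1=C(C)C=C2CC(C)(C(=O)OCC=C)C(=O)C(C)[C@H]2[C@@H]1/C=C(\C)[C@](C)(/C=C/C(=O)OC)CO[Si](C)(C)C(C)(C)C
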